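- Target grew in a nearly straight line in the ash run, up to 45.8% of the charge at 6.00 min, so I reckoned it as a pace (near zero-order).

| flask | substrate | enzyme | remark | time |
|---|---|---|---|---|
| ash | 0.10 M | 12 µM | run made earlier |  |
| alder | 0.10 M | 54 µM | run made earlier |  |
| birch | 0.10 M | 180 µM | run made earlier |  |
| larch | 0.079 M | 50 µM | run made earlier |  |
| north | 0.10 M | 50 µM |  | 6.0 min |
| north-east | 0.30 M | 15 µM |  | 6.0 min |
| west | 0.025 M | 200 µM |  | 6.0 min |
| east | 0.15 M | 12 µM |  | 6.0 min |

| run | time / min | target / % | substrate / % |
|---|---|---|---|
| ash | 1.33 | 10.5 | 89.0 |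
| ash | 2.50 | 20.2 | 79.4 |
| ash | 4.00 | 31.5 | 68.2 |
| ash | 5.00 | 38.9 | 61.5 |
| ash | 6.00 | 45.8 | 54.3 |
| alder | 0.500 | 18.5 | 81.6 |
| alder | 0.833 | 30.4 | 69.7 |
| alder | 1.50 | 52.4 | 47.3 |
| alder | 3.00 | 85.5 | 13.2 |
| alder | 6.00 | 94.3 | 3.3 |
| birch | 1.33 | 93.4 | 4.5 |
| birch | 2.50 | 94.2 | 1.6 |
| birch | 4.00 | 92.4 | 0.6 |
| birch | 5.00 | 90.7 | 1.0 |
| birch | 6.00 | 89.2 | 0.3 |
| larch | 1.33 | 52.8 | 47.0 |
| larch | 2.50 | 82.0 | 18.2 |
| larch | 4.00 | 91.4 | 7.3 |
| larch | 5.00 | 93.0 | 5.2 |
| larch | 6.00 | 93.7 | 3.6 |

(standard deviation of a reading: 0.3 percentage points)

* the flasks by amount of target, in percent of the substrate charged, highest first, at 6.0 min (north / north-east / west / east)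
* the same order at 80 s (north / north-east / west / east)
* the amount of target, in percent of the substrate charged of the flask you put first, at 6.0 min
* the amount of target, in percent of the substrate charged of the flask you put last, at 6.0 min

- the numbers in the tables scatter with a standard deviation of 0.3 percentage points

- The first instants: from that last ash reading I took 636 min⁻¹ as the pace, the target made per enzyme per minute, the turnover frequency.
- Alder gave 647 min⁻¹ at 1.50 min and larch gave 627 min⁻¹ at 1.33 min, close to the ash pace.
- So I defined the reach of a flask as w·c(enzyme)·t/c(substrate): the share of the charge this pace can make in the time.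
- The middle: at 80 s the reach was 679% in west, 42.4% in north, 6.79% in east and 4.24% in north-east, and that gave my order.
- At 6.0 min the reach was 30.5% in east and 19.1% in north-east. Both stayed under 100%, so I read them as target. Both flasks held more substrate than any earlier run, so I was trusting the pace there.
- The end: the reach at 6.0 min was 191% in north and 3053% in west, both over 100%, so I turned to the loss of target.
- In the birch readings, target and substrate together fell at 0.0194 min⁻¹ after 2.50 min. I scaled that with enzyme.
- By that rate I reckoned 87.8% of the charge kept in west. For north I reckoned 96.8%, and after taking off the 3.3% of substrate left in alder I expected 93.5% of target in north, more than the share kept in west.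
- The forecast gave north > west > east > north-east at 6.0 min and west > north > east > north-east at 80 s, with 93.8% for the first flask and 23.3% for the last, higher than my north-east reach, holding that “rate scales with enzyme”.
- The simulation gave north > west > east > north-east at 6.0 min and west > north > east > north-east at 80 s, with north at 94.0%, west at 86.2%, east at 31.6% and north-east at 20.0%. East still held 68% of its substrate at 6.00 min and north-east 80%, and the target of each stood a little above its reach. West was down to 3.59% of substrate at 3.00 min, and from then its target fell from 90.3% to 86.2% at 6.00 min while isomer of the product rose from 6.03% to 11.9%.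

    enzyme → spent catalyst A (k = 0.00808 min⁻¹)
    substrate + enzyme → target + enzyme, rate k2*[substrate]^2*[enzyme]/(1 + ([substrate]/Kh2)^2) (19.1 mM, k = 32500 M⁻² s⁻¹)
    target + enzyme ⇌ isomer of the product + enzyme, rate k3*[enzyme]*[target] forward; the back reaction follows from the equilibrium constant (K = 2.31, k = 127 M⁻¹ min⁻¹)
    enzyme + target → spent catalyst B (k = 0.510 M⁻¹ min⁻¹)

- The second flask was north read at 2.5 min. Its reach was 79.5%, under 100%, so I expected about that much target. It held 74.8%, a little less, with 24.6% of substrate left.

The earlier runs and the new flask stem from a simulated flask with constants of no real substance, noise included.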